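**Retrosynthetic overview**
1. The strategy rests on the dihydrobenzofuran: C3 carries the exocyclic CH2OH and is bonded to arene carbon C3a, which sits between C4 (OMe) and C7a (ring O). This is what a 5-methoxyflavanone leaves behind when its C4 is pushed out of the ring. The target is therefore traced back (ester reduction, pivalate and benzyl removal) to the trans methyl 2-aryl-2,3-dihydrobenzofuran-3-carboxylate 24.
2. Ester 24 comes from the (2S)-5-methoxyflavanone 21 by oxidative ring contraction: arene carbon C4a shifts from C4 to C3 and C4 becomes the ester carbon.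
3. Flavanone 21 comes from 5-methoxychromone 17 and arylboronic acid 20 by rhodium-catalysed asymmetric 1,4-addition. Chromone 17 comes from acetophenone 15, made by ortho-lithiation of the resorcinol bis-ether 13 between its two oxygens.
4. The tetrahydrofuran of 13 comes from triol 11 by cationic cycloetherification. Triol 11 comes from the aldol of (S)-β-benzyl-γ-butyrolactone 7 with O-benzylisovanillin 8, and 7 from aldehyde 1 by Stobbe condensation and asymmetric hydrogenation.
5. Ring order: butyrolactone (temporary), tetrahydrofuran, pyranone (chromone, then flavanone), contraction to the dihydrofuran.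

Key step: step 14

Remark: 3-hydroxy-5-methoxybenzaldehyde, O-benzylisovanillin and 4-bromo-2-methoxyphenol are taken as purchased. In steps 3 and 13 the stated product configuration is the specification; the ligand antipode that delivers it is fixed on the first run by correlation (sign of rotation of lactone 7, CD of flavanone 21). R* stands for the (3S,4S,5R)-5-[3-(benzyloxy)-4-methoxyphenyl]-4-[(benzyloxy)methyl]oxolan-3-yl group.

**Step 1**
Reactants: 1 3-hydroxy-5-methoxybenzaldehyde
Product: 2 3-methoxy-5-(methoxymethoxy)benzaldehyde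
Conditions: MOMCl, i-Pr2NEt, CH2Cl2, 0 °C to rt
Reagents that add atoms: chloromethyl methyl ether, COCCl
Why: O-alkylation of the phenol (Williamson type) should give the MOM ether, which later serves as ortho-directing group and as the latent ring oxygen of the chromone.

**Step 2**
Reactants: 2 3-methoxy-5-(methoxymethoxy)benzaldehyde; 3 dimethyl succinate
Product: 4 (E)-3-(methoxycarbonyl)-4-[3-methoxy-5-(methoxymethoxy)phenyl]but-3-enoic acid
Conditions: NaOMe, MeOH, reflux; then cold dilute HCl to pH 3
Reagents that add atoms: none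
Why: Stobbe condensation (aldol, lactonisation to the paraconate, E1cB opening) should give the E half-ester with the free acid on the CH2 arm.

**Step 3**
Reactants: 4 (E)-3-(methoxycarbonyl)-4-[3-methoxy-5-(methoxymethoxy)phenyl]but-3-enoic acid
Product: 5 (3S)-3-(methoxycarbonyl)-4-[3-methoxy-5-(methoxymethoxy)phenyl]butanoic acid
Conditions: H2 (5 bar), [Rh(cod)2]BF4 (1 mol %), Et-DuPhos (1.1 mol %, antipode giving 3S), Et3N (1 equiv), MeOH, rt
Reagents that add atoms: none
Why: Rhodium-bisphosphine asymmetric hydrogenation of an itaconate-type half-ester, in which carboxylate-assisted binding lets the ligand set the C3 stereocentre (S), the future tetrahydrofuran C4.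

**Step 4**
Reactants: 5 (3S)-3-(methoxycarbonyl)-4-[3-methoxy-5-(methoxymethoxy)phenyl]butanoic acid
Product: 7 (4S)-4-[3-methoxy-5-(methoxymethoxy)benzyl]oxolan-2-one, via hydroxy acid 6 (not isolated)
Conditions: LiBH4, THF, 0 °C to rt; then 1 M HCl to pH 2–3, 0 °C to rt (brief)
Reagents that add atoms: none
Why: LiBH4 reduces the methyl ester but not the lithium carboxylate, and the γ-hydroxy acid lactonises on acidification without touching the stereocentre (chemoselective reduction, lactonisation).

**Step 5**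
Reactants: 7 (4S)-4-[3-methoxy-5-(methoxymethoxy)benzyl]oxolan-2-one; 8 3-(benzyloxy)-4-methoxybenzaldehyde
Product: 10 (3R,4S)-3-{[3-(benzyloxy)-4-methoxyphenyl](hydroxy)methyl}-4-[3-methoxy-5-(methoxymethoxy)benzyl]oxolan-2-one (both carbinol epimers), via lithium enolate 9 (not isolated)
Conditions: LDA, THF, −78 °C; then 8, −78 °C; sat. NH4Cl at −78 °C
Reagents that add atoms: none
Why: Lithium enolate aldol addition in which the aldehyde approaches anti to the C4 benzyl group, setting C3 trans to C4; the carbinol centre forms as a mixture that step 7 makes irrelevant.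

**Step 6**
Reactants: 10 aldol adduct (both carbinol epimers)
Product: 11 (2S,3S)-2-{[3-(benzyloxy)-4-methoxyphenyl](hydroxy)methyl}-3-[3-methoxy-5-(methoxymethoxy)benzyl]butane-1,4-diol (both carbinol epimers)
Conditions: LiAlH4, THF, 0 °C; Rochelle salt work-up
Reagents that add atoms: none
Why: Hydride reduction of the lactone to the 1,4-diol leaves the benzylic alcohol, the MOM ether and the benzyl ether untouched.

**Step 7**
Reactants: 11 triol (both carbinol epimers)
Product: 12 {(2R,3S,4S)-2-[3-(benzyloxy)-4-methoxyphenyl]-4-[3-methoxy-5-(methoxymethoxy)benzyl]oxolan-3-yl}methanol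
Conditions: camphorsulfonic acid (10 mol %), CH2Cl2, 0 °C, close monitoring; Et3N quench
Reagents that add atoms: none
Why: Acid-catalysed dehydrative cycloetherification (SN1) in which the p-methoxybenzylic cation from either epimer is captured by the hydroxyl of the C4 arm to close the five-membered ring; C2 is set under reversible conditions with the aryl group trans to both neighbouring substituents.

**Step 8**
Reactants: 12 tetrahydrofuran alcohol
Product: 13 (2R,3S,4S)-2-[3-(benzyloxy)-4-methoxyphenyl]-3-[(benzyloxy)methyl]-4-[3-methoxy-5-(methoxymethoxy)benzyl]oxolane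
Conditions: NaH, BnBr, n-Bu4NI (cat.), THF/DMF, 0 °C to rt
Reagents that add atoms: benzyl bromide, BrCc1ccccc1
Why: Williamson etherification of the only free hydroxyl gives a protecting group that survives organolithium, acid and hydride and leaves together with the phenolic benzyl ether at the end.

**Step 9**
Reactants: 13 bis-benzyl tetrahydrofuran
Product: 15 1-[2-methoxy-6-(methoxymethoxy)-4-(R*-methyl)phenyl]ethan-1-one, via aryllithium 14 (not isolated)
Conditions: n-BuLi (1.3 equiv), THF, −20 to 0 °C; then MeC(O)N(OMe)Me, −78 to 0 °C; sat. NH4Cl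
Reagents that add atoms: N-methoxy-N-methylacetamide, CON(C)C(C)=O
Why: Directed ortho-metalation at the ring A C–H flanked by OMe and OMOM, the most acidic aryl position in the molecule, followed by Weinreb amide acylation that stops at the ketone.

**Step 10**
Reactants: 15 acetophenone
Product: 17 5-methoxy-7-(R*-methyl)-4H-chromen-4-one, via enaminone 16 (not isolated)
Conditions: Me2NCH(OMe)2, toluene, 100 °C; concentrate; then 2 M HCl, THF, rt to 40 °C
Reagents that add atoms: N,N-dimethylformamide dimethyl acetal, COC(OC)N(C)C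
Why: Enaminone formation at the methyl ketone, then acid removes the MOM group and the freed phenol closes the pyranone by addition–elimination of dimethylamine (enaminone route to chromones); only the former MOM oxygen can cyclise, so the methoxy group ends at C5.

**Step 11**
Reactants: 18 4-bromo-2-methoxyphenol
Product: 19 4-bromo-2-methoxyphenyl pivalate
Conditions: PivCl, Et3N, DMAP (cat.), CH2Cl2, 0 °C to rt
Reagents that add atoms: pivaloyl chloride, CC(C)(C)C(Cl)=O
Why: Acylation of the phenol installs the electron-withdrawing ester that later lowers the migratory aptitude of ring B.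

**Step 12**
Reactants: 19 4-bromo-2-methoxyphenyl pivalate
Product: 20 [3-methoxy-4-(pivaloyloxy)phenyl]boronic acid
Conditions: B2(OH)4, PdCl(XPhos)(2'-aminobiphenyl-2-yl) (1 mol %), XPhos (2 mol %), KOAc, EtOH, 80 °C
Reagents that add atoms: tetrahydroxydiboron, OB(O)B(O)O
Why: Palladium-catalysed Miyaura-type borylation with tetrahydroxydiboron gives the boronic acid directly and tolerates the hindered aryl ester.

**Step 13**
Reactants: 17 chromone; 20 [3-methoxy-4-(pivaloyloxy)phenyl]boronic acid
Product: 21 (2S)-5-methoxy-2-[3-methoxy-4-(pivaloyloxy)phenyl]-7-(R*-methyl)chroman-4-one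
Conditions: [RhCl(C2H4)2]2 (2.5 mol %), MeO-F12-BIPHEP (5.5 mol %, antipode giving 2S), 20 (3 equiv), aq. KOH (0.2 equiv), toluene/H2O, 25–35 °C
Reagents that add atoms: none
Why: Hayashi–Miyaura rhodium-catalysed asymmetric conjugate addition, in which the aryl-rhodium species adds to chromone C2 on the face chosen by the electron-poor bisphosphine (catalyst control; the tetrahydrofuran stereocentres are remote), setting C2 as S.

**Step 14**
Reactants: 21 (2S)-flavanone
Product: 24 methyl (2S,3S)-4-methoxy-2-[3-methoxy-4-(pivaloyloxy)phenyl]-6-(R*-methyl)-2,3-dihydro-1-benzofuran-3-carboxylate (trans), via enol ether 22 (not isolated), via orthoester 23 (not isolated)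
Conditions: PhI(OAc)2 (1.3 equiv), conc. H2SO4 (cat.), HC(OMe)3, 0 °C to rt; aq. NaHCO3 work-up
Reagents that add atoms: trimethyl orthoformate, COC(OC)OC; water, O
Why: Acid and the orthoformate turn the C4 ketone into enol ether 22; PhI(OAc)2 then attacks C3 anti to the equatorial C2 aryl group and methanol caps C4, so that the C3–I bond is equatorial and antiperiplanar to the ring bond C4–C4a. That bond migrates as iodobenzene leaves: arene carbon C4a attacks C3 through a bridged phenonium-type transition state (three-membered closure, then opening), which forms C3a–C3, contracts the pyranone to the dihydrofuran and leaves old C4 outside the ring as a dimethoxycarbenium ion that is trapped as orthoester 23 and hydrolysed to the methyl ester on work-up. The closest known reaction type is the oxidative ring contraction of flavanones by Tl(NO3)3 or aryl-λ3-iodanes in trimethyl orthoformate to trans methyl 2-aryl-2,3-dihydrobenzofuran-3-carboxylates. The new stereocentre C3 is controlled by C2: anti iodination followed by migration with inversion at C3 places the ester carbon trans to the aryl group, and C2 itself is not touched. The step needs ring-bond migration to win over the shift of ring B from C2 to C3 (isoflavone) and over dehydrogenation to the flavone; the migrating carbon C4a is flanked by two oxygen-bearing carbons (C5–OMe and C8a–O1) and migrates readily, while the pivalate makes ring B a poor migrating group and the diequatorial iodane cannot align the C2–aryl bond.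

**Step 15**
Reactants: 24 trans methyl ester
Product: 25 4-[(2S,3R)-3-(hydroxymethyl)-4-methoxy-6-(R*-methyl)-2,3-dihydro-1-benzofuran-2-yl]-2-methoxyphenol
Conditions: LiAlH4, THF, −10 to 0 °C; Rochelle salt work-up
Reagents that add atoms: none
Why: Hydride reduction converts the ester to the primary alcohol and cleaves the aryl pivalate in one operation, faster than any epimerisation at C3, which is in any case the stable trans isomer.

**Step 16**
Reactants: 25 bis-benzyl ether
Product: 26 5-[(2R,3S,4S)-4-{[(2S,3R)-2-(4-hydroxy-3-methoxyphenyl)-3-(hydroxymethyl)-4-methoxy-2,3-dihydro-1-benzofuran-6-yl]methyl}-3-(hydroxymethyl)oxolan-2-yl]-2-methoxyphenol (CNP0242386.1)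
Conditions: H2 (1 atm), Pd/C (10 %), EtOAc/MeOH, rt, stopped at uptake of 2 equiv
Reagents that add atoms: none
Why: Catalytic hydrogenolysis removes the phenolic and the primary O-benzyl ethers, which cleave faster under neutral conditions than the two cyclic benzylic C–O bonds.

**Compound list**
1 | 3-hydroxy-5-methoxybenzaldehyde | COc1cc(O)cc(C=O)c1 | starting material
2 | 3-methoxy-5-(methoxymethoxy)benzaldehyde | COCOc1cc(OC)cc(C=O)c1 | intermediate
3 | dimethyl succinate | COC(=O)CCC(=O)OC | starting material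
4 | (E)-3-(methoxycarbonyl)-4-[3-methoxy-5-(methoxymethoxy)phenyl]but-3-enoic acid | COC(=O)/C(CC(=O)O)=C/c1cc(OC)cc(OCOC)c1 | intermediate
5 | (3S)-3-(methoxycarbonyl)-4-[3-methoxy-5-(methoxymethoxy)phenyl]butanoic acid | COC(=O)[C@@H](Cc1cc(OC)cc(OCOC)c1)CC(=O)O | intermediate
6 | (3S)-3-(hydroxymethyl)-4-[3-methoxy-5-(methoxymethoxy)phenyl]butanoic acid | OC[C@@H](Cc1cc(OC)cc(OCOC)c1)CC(=O)O | intermediate
7 | (4S)-4-[3-methoxy-5-(methoxymethoxy)benzyl]oxolan-2-one | O=C1OC[C@@H](Cc2cc(OC)cc(OCOC)c2)C1 | intermediate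
8 | 3-(benzyloxy)-4-methoxybenzaldehyde | COc1ccc(C=O)cc1OCc1ccccc1 | starting material
9 | lithium enolate of lactone 7 | [Li]OC1=C[C@H](Cc2cc(OC)cc(OCOC)c2)CO1 | intermediate
10 | (3R,4S)-3-{[3-(benzyloxy)-4-methoxyphenyl](hydroxy)methyl}-4-[3-methoxy-5-(methoxymethoxy)benzyl]oxolan-2-one, carbinol epimers | O=C1OC[C@@H](Cc2cc(OC)cc(OCOC)c2)[C@@H]1C(O)c1ccc(OC)c(OCc2ccccc2)c1 | intermediate
11 | (2S,3S)-2-{[3-(benzyloxy)-4-methoxyphenyl](hydroxy)methyl}-3-[3-methoxy-5-(methoxymethoxy)benzyl]butane-1,4-diol, carbinol epimers | OC[C@@H](Cc1cc(OC)cc(OCOC)c1)[C@@H](CO)C(O)c1ccc(OC)c(OCc2ccccc2)c1 | intermediate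
12 | {(2R,3S,4S)-2-[3-(benzyloxy)-4-methoxyphenyl]-4-[3-methoxy-5-(methoxymethoxy)benzyl]oxolan-3-yl}methanol | COc1ccc([C@@H]2OC[C@@H](Cc3cc(OC)cc(OCOC)c3)[C@H]2CO)cc1OCc1ccccc1 | intermediate
13 | (2R,3S,4S)-2-[3-(benzyloxy)-4-methoxyphenyl]-3-[(benzyloxy)methyl]-4-[3-methoxy-5-(methoxymethoxy)benzyl]oxolane | COc1ccc([C@@H]2OC[C@@H](Cc3cc(OC)cc(OCOC)c3)[C@H]2COCc2ccccc2)cc1OCc1ccccc1 | intermediate
14 | aryllithium of 13, lithium on ring A between OMe and OMOM | COc1ccc([C@@H]2OC[C@@H](Cc3cc(OC)c([Li])c(OCOC)c3)[C@H]2COCc2ccccc2)cc1OCc1ccccc1 | intermediate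
15 | 1-[2-methoxy-6-(methoxymethoxy)-4-(R*-methyl)phenyl]ethan-1-one | COc1ccc([C@@H]2OC[C@@H](Cc3cc(OC)c(C(C)=O)c(OCOC)c3)[C@H]2COCc2ccccc2)cc1OCc1ccccc1 | intermediate
16 | (E)-3-(dimethylamino)-1-[2-methoxy-6-(methoxymethoxy)-4-(R*-methyl)phenyl]prop-2-en-1-one | COc1ccc([C@@H]2OC[C@@H](Cc3cc(OC)c(C(=O)/C=C/N(C)C)c(OCOC)c3)[C@H]2COCc2ccccc2)cc1OCc1ccccc1 | intermediate
17 | 5-methoxy-7-(R*-methyl)-4H-chromen-4-one | COc1ccc([C@@H]2OC[C@@H](Cc3cc(OC)c4c(c3)OC=CC4=O)[C@H]2COCc2ccccc2)cc1OCc1ccccc1 | intermediate
18 | 4-bromo-2-methoxyphenol | COc1cc(Br)ccc1O | starting material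
19 | 4-bromo-2-methoxyphenyl pivalate | COc1cc(Br)ccc1OC(=O)C(C)(C)C | intermediate
20 | [3-methoxy-4-(pivaloyloxy)phenyl]boronic acid | COc1cc(B(O)O)ccc1OC(=O)C(C)(C)C | intermediate
21 | (2S)-5-methoxy-2-[3-methoxy-4-(pivaloyloxy)phenyl]-7-(R*-methyl)chroman-4-one | COc1ccc([C@@H]2OC[C@@H](Cc3cc(OC)c4c(c3)O[C@H](c3ccc(OC(=O)C(C)(C)C)c(OC)c3)CC4=O)[C@H]2COCc2ccccc2)cc1OCc1ccccc1 | intermediate
22 | (2S)-4,5-dimethoxy-2-[3-methoxy-4-(pivaloyloxy)phenyl]-7-(R*-methyl)-2H-chromene | COc1ccc([C@@H]2OC[C@@H](Cc3cc(OC)c4c(c3)O[C@H](c3ccc(OC(=O)C(C)(C)C)c(OC)c3)C=C4OC)[C@H]2COCc2ccccc2)cc1OCc1ccccc1 | intermediate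
23 | (2S,3S)-4-methoxy-2-[3-methoxy-4-(pivaloyloxy)phenyl]-6-(R*-methyl)-3-(trimethoxymethyl)-2,3-dihydro-1-benzofuran | COc1ccc([C@@H]2OC[C@@H](Cc3cc(OC)c4c(c3)O[C@H](c3ccc(OC(=O)C(C)(C)C)c(OC)c3)[C@H]4C(OC)(OC)OC)[C@H]2COCc2ccccc2)cc1OCc1ccccc1 | intermediate
24 | methyl (2S,3S)-4-methoxy-2-[3-methoxy-4-(pivaloyloxy)phenyl]-6-(R*-methyl)-2,3-dihydro-1-benzofuran-3-carboxylate (trans) | COc1ccc([C@@H]2OC[C@@H](Cc3cc(OC)c4c(c3)O[C@H](c3ccc(OC(=O)C(C)(C)C)c(OC)c3)[C@H]4C(=O)OC)[C@H]2COCc2ccccc2)cc1OCc1ccccc1 | intermediate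
25 | 4-[(2S,3R)-3-(hydroxymethyl)-4-methoxy-6-(R*-methyl)-2,3-dihydro-1-benzofuran-2-yl]-2-methoxyphenol | COc1ccc([C@@H]2OC[C@@H](Cc3cc(OC)c4c(c3)O[C@H](c3ccc(O)c(OC)c3)[C@H]4CO)[C@H]2COCc2ccccc2)cc1OCc1ccccc1 | intermediate
26 | 5-[(2R,3S,4S)-4-{[(2S,3R)-2-(4-hydroxy-3-methoxyphenyl)-3-(hydroxymethyl)-4-methoxy-2,3-dihydro-1-benzofuran-6-yl]methyl}-3-(hydroxymethyl)oxolan-2-yl]-2-methoxyphenol | COc1ccc([C@@H]2OC[C@@H](Cc3cc(OC)c4c(c3)O[C@H](c3ccc(O)c(OC)c3)[C@H]4CO)[C@H]2CO)cc1O | target

**Step count**
Total: 16 steps. Longest linear sequence: 14 steps (steps 1–10 and 13–16); steps 11–12 make the boronic acid on a side branch.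

**Steps most likely to fail**

Step 14. The iodane adduct may lose the C2 hydrogen instead of rearranging (dehydrogenation to the flavone), ring B may shift from C2 to C3, or the acid may ionise the benzylic C–O bond of the tetrahydrofuran before the oxidant is consumed. The fallback keeps the same aryl shift but drives it from a carbene instead of an iodane (Wolff ring contraction). It sets out from flavanone 21. Detrifluoroacetylative diazo transfer (LiHMDS, CF3CO2CH2CF3, THF, −78 °C; then MsN3, Et3N, MeCN) should give the 3-diazo derivative of 21 F1 (C2 unchanged in space). Photolysis in methanol should expel nitrogen, shift C4a from C4 to C3 and trap the ketene as the methyl ester. A short treatment with catalytic DBU should bring the C3 epimers to the trans ester, which is compound 24, where the route is rejoined.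

Step 13. The electron-rich 5-methoxychromone may react slowly, so that protodeboronation and base-induced opening of the pyranone (which erodes C2) compete, or facial selectivity may be insufficient. The fallback builds C2 by aldol addition and closes the ring with inversion. It sets out from acetophenone 15. The boron enolate of 15 (Ipc2BCl antipode giving the R carbinol, Et3N, −78 °C) is added to vanillin pivalate F2 (from vanillin and pivaloyl chloride) to give the (R)-β-hydroxy ketone F3. Dilute HCl in THF at rt removes the ortho-acyl MOM ether to give the phenol F4. Mitsunobu cyclisation (PPh3, DIAD, THF, 0 °C) displaces the benzylic hydroxyl with inversion and should give the (2S)-flavanone 21, where the route is rejoined.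

Step 7. Under reversible acidic ionisation the benzylic cation may be intercepted by the dialkoxy ring A (Friedel–Crafts closure to an aryltetralin), or the MOM ether may be lost on longer exposure. The fallback generates the same ring by oxidative C–H etherification under non-acidic, irreversible conditions. It sets out from lactone 7. Alkylation of its lithium enolate (LDA, THF, −78 °C) with 3-(benzyloxy)-4-methoxybenzyl bromide F5 (from the commercial benzyl alcohol and PBr3) occurs anti to the C4 substituent and should give the trans dibenzyl lactone F6. LiAlH4 reduces it to the diol F7. DDQ in CH2Cl2/pH 7 buffer at 0 °C abstracts hydride only from the p-methoxybenzylic CH2, and the hydroxyl on the C4 arm closes the ring with the aryl group trans, to give tetrahydrofuran alcohol 12, where the route is rejoined.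

**Further compounds**
F1 | step 14 | 3-diazo derivative of flavanone 21 | COc1ccc([C@@H]2OC[C@@H](Cc3cc(OC)c4c(c3)O[C@H](c3ccc(OC(=O)C(C)(C)C)c(OC)c3)C(=[N+]=[N-])C4=O)[C@H]2COCc2ccccc2)cc1OCc1ccccc1
F2 | step 13 | 4-formyl-2-methoxyphenyl pivalate (vanillin pivalate) | COc1cc(C=O)ccc1OC(=O)C(C)(C)C
F3 | step 13 | (3R)-3-hydroxy-1-[2-methoxy-6-(methoxymethoxy)-4-(R*-methyl)phenyl]-3-[3-methoxy-4-(pivaloyloxy)phenyl]propan-1-one | COc1ccc([C@@H]2OC[C@@H](Cc3cc(OC)c(C(=O)C[C@@H](O)c4ccc(OC(=O)C(C)(C)C)c(OC)c4)c(OCOC)c3)[C@H]2COCc2ccccc2)cc1OCc1ccccc1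
F4 | step 13 | (3R)-3-hydroxy-1-[2-hydroxy-6-methoxy-4-(R*-methyl)phenyl]-3-[3-methoxy-4-(pivaloyloxy)phenyl]propan-1-one | COc1ccc([C@@H]2OC[C@@H](Cc3cc(OC)c(C(=O)C[C@@H](O)c4ccc(OC(=O)C(C)(C)C)c(OC)c4)c(O)c3)[C@H]2COCc2ccccc2)cc1OCc1ccccc1
F5 | step 7 | 3-(benzyloxy)-4-methoxybenzyl bromide | COc1ccc(CBr)cc1OCc1ccccc1
F6 | step 7 | (3S,4S)-3-[3-(benzyloxy)-4-methoxybenzyl]-4-[3-methoxy-5-(methoxymethoxy)benzyl]oxolan-2-one (trans) | O=C1OC[C@@H](Cc2cc(OC)cc(OCOC)c2)[C@@H]1Cc1ccc(OC)c(OCc2ccccc2)c1
F7 | step 7 | (2S,3S)-2-[3-(benzyloxy)-4-methoxybenzyl]-3-[3-methoxy-5-(methoxymethoxy)benzyl]butane-1,4-diol | OC[C@@H](Cc1cc(OC)cc(OCOC)c1)[C@@H](CO)Cc1ccc(OC)c(OCc2ccccc2)c1
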